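**Retrosynthetic overview**

- Target 12 ⇒ cis-diol 9 + angelic acid 10. The last bond made is the C3–O ester, by acylation at oxygen with no change at C3.
- 9 ⇒ boronic acid 3 + enal 6. Ring B (the dihydrofuran) is closed by making C3a–C3 and O1–C2 in one flask: aryl transfer from zinc to the CHO carbon (becomes C3), then 5-exo attack of the neighbouring phenoxide O1 on a π-allylpalladium terminus (becomes C2).
- Enabling feature: C2 of ring B carries a 2-(acetoxymethyl)allyl group. C2–C(=CH2)–CH2OAc is the allylic transposition isomer of C2=C(CH2OAc)2, whose two arms are identical, so C3, C2 and the whole side chain map onto one achiral, geometry-free enal. C3a and O1 are an ortho carbon/oxygen pair of the resorcinol ring A.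
- 3 ⇐ bromination and borylation of 2′,4′-dihydroxyacetophenone 1 (ring A is bought, ring B is formed in step 4); 6 ⇐ Wittig reaction of 1,3-diacetoxyacetone 4. No protecting groups are used.

Key step: step 4

Assumption: (+)-MIB is taken to deliver the aryl group to the Re face of enal 6; if this sense proves opposite, the ligand antipode is used and nothing else changes. The bisphosphine enantiomer that furnishes 2R is the one used.

**Route**

Step 1
Reactants: 1 1-(2,4-dihydroxyphenyl)ethanone
Product: 2 1-(5-bromo-2,4-dihydroxyphenyl)ethanone
Conditions: NBS (1.0 equiv), MeCN, 0 °C to rt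
Reagents that add atoms: N-bromosuccinimide, O=C1CCC(=O)N1Br
Why: Electrophilic aromatic bromination directed by the free 4-OH; C5 (ortho to 4-OH, para to the chelated 2-OH) is the open activated position, C3 being flanked by both oxygens, so the 5-bromo isomer should predominate.

Step 2
Reactants: 2 1-(5-bromo-2,4-dihydroxyphenyl)ethanone
Product: 3 (5-acetyl-2,4-dihydroxyphenyl)boronic acid
Conditions: B2(OH)4, Pd(OAc)2 (2 mol%), XPhos (4 mol%), KOAc, EtOH, 80 °C; isolated by extraction and used without chromatography
Reagents that add atoms: tetrahydroxydiboron, OB(O)B(O)O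
Why: Miyaura-type borylation (oxidative addition of the aryl bromide to zerovalent palladium, acetate-assisted transmetallation with the diboron reagent, reductive elimination) should give the boronic acid directly, with the free phenols and the ketone tolerated under the weakly basic conditions.

Step 3
Reactants: 4 2-oxopropane-1,3-diyl diacetate (1,3-diacetoxyacetone); 5 (triphenylphosphoranylidene)acetaldehyde
Product: 6 2-(2-oxoethylidene)propane-1,3-diyl diacetate [4-acetoxy-3-(acetoxymethyl)but-2-enal]
Conditions: toluene, 80 °C, 4 in slight excess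
Reagents that add atoms: none
Why: Wittig olefination with a stabilised ylide; the ketone is activated by its two α-acyloxy groups and is symmetric, so no alkene geometry arises, and the β,β-disubstituted enal formed should react more slowly with the ylide than the ketone kept in excess.

Step 4
Reactants: 3 (5-acetyl-2,4-dihydroxyphenyl)boronic acid (1.5 equiv); 6 2-(2-oxoethylidene)propane-1,3-diyl diacetate
Product: 9 2-[(2R,3R)-5-acetyl-3,6-dihydroxy-2,3-dihydro-1-benzofuran-2-yl]prop-2-en-1-yl acetate, via arylzinc reagent 7 (not isolated), via zinc alkoxide adduct 8 (not isolated)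
Conditions: Et2Zn (8 equiv), toluene, 60 °C; (+)-MIB [(2R)-3-exo-morpholinoisoborneol, 10 mol%], then 6, 0 °C; MeOH (quench of Et–Zn); then Pd2(dba)3·CHCl3 (2.5 mol%), DACH-phenyl bisphosphine [N,N′-trans-cyclohexane-1,2-diylbis(2-diphenylphosphanylbenzamide), 7.5 mol%, the enantiomer that gives 2R in 9], THF, 0 °C to rt; aq NH4Cl
Reagents that add atoms: none
Why: Boron-to-zinc exchange gives arylzinc 7, and the zinc amino-alkoxide formed from (+)-MIB transfers its aryl group 1,2 to the Re face of enal 6 (closest known type: amino-alcohol-catalysed asymmetric aryl transfer from arylboronic acid/Et2Zn to enals), which makes the C3a–C3 bond and the S carbinol centre of 8 that is C3 of the product (R in 9 only because the CIP order changes once C2 carries O1). Zerovalent palladium then ionises one of the two equivalent acetoxymethyl arms of 8 and the ortho zinc phenoxide O1 attacks the substituted allyl terminus anti to palladium (closest known type: asymmetric Tsuji–Trost cyclisation of o-(4-acyloxy-3-methylbut-2-enyl)phenols to 2-isopropenyl-2,3-dihydrobenzofurans, with zinc alkoxides as competent oxygen nucleophiles), which makes the O1–C2 bond and leaves the other arm as the CH2OAc of the target. Ring B closes in the 5-exo mode on the π-allyl terminus C2, the alternative attack of O1 on the CH2 terminus being a 7-endo closure. C3 is controlled by the amino alcohol catalyst and C2 by the bisphosphine ligand, which chooses the allyl face after π–σ–π equilibration through the unsubstituted CH2 terminus, so that the cis 2R,3R relation is set by the catalyst and not by the C3 substituent. The step needs aryl over ethyl transfer and 1,2 over 1,4 addition, secured by the mixed aryl(ethyl)zinc and the fully substituted β-carbon, and O1 over the other two oxygens as nucleophile, secured because only O1 can reach C2 through a five-membered transition state, the C6 phenoxide being para to C3a and held by the acetyl group, and because the C3 alkoxide is no leaving group, so that the benzylic carbon cannot ionise.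

Step 5
Reactants: 9 2-[(2R,3R)-5-acetyl-3,6-dihydroxy-2,3-dihydro-1-benzofuran-2-yl]prop-2-en-1-yl acetate; 10 angelic acid [(2Z)-2-methylbut-2-enoic acid]
Product: 12 (2R,3R)-5-acetyl-2-[3-(acetyloxy)prop-1-en-2-yl]-6-hydroxy-2,3-dihydro-1-benzofuran-3-yl (2Z)-2-methylbut-2-enoate, via mixed anhydride 11 (not isolated)
Conditions: 10 (1.1 equiv), 2,4,6-trichlorobenzoyl chloride, Et3N, toluene, rt; then 9, 60 °C
Reagents that add atoms: none
Why: Mixed-anhydride (Yamaguchi-type) esterification run without a nucleophilic amine catalyst, the known way to keep the Z geometry of angelates; acylation takes place at oxygen, so C3 keeps its configuration, and the secondary C3–OH should react in preference to the C6 phenol that is hydrogen-bonded to the acetyl group.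

**Compound list**

1 | 1-(2,4-dihydroxyphenyl)ethanone | CC(=O)c1ccc(O)cc1O | starting material
2 | 1-(5-bromo-2,4-dihydroxyphenyl)ethanone | CC(=O)c1cc(Br)c(O)cc1O | intermediate
3 | (5-acetyl-2,4-dihydroxyphenyl)boronic acid | CC(=O)c1cc(B(O)O)c(O)cc1O | intermediate
4 | 2-oxopropane-1,3-diyl diacetate | CC(=O)OCC(=O)COC(C)=O | starting material
5 | (triphenylphosphoranylidene)acetaldehyde | O=CC=P(c1ccccc1)(c1ccccc1)c1ccccc1 | starting material
6 | 2-(2-oxoethylidene)propane-1,3-diyl diacetate | CC(=O)OCC(COC(C)=O)=CC=O | intermediate
7 | [5-acetyl-2,4-bis(ethylzinciooxy)phenyl](ethyl)zinc | CC[Zn]c1cc(C(C)=O)c(O[Zn]CC)cc1O[Zn]CC | intermediate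
8 | tris(ethylzinc) salt of 2-[(2S)-2-(5-acetyl-2,4-dihydroxyphenyl)-2-hydroxyethylidene]propane-1,3-diyl diacetate | CC(=O)c1cc([C@H](C=C(COC(C)=O)COC(C)=O)O[Zn]CC)c(O[Zn]CC)cc1O[Zn]CC | intermediate
9 | 2-[(2R,3R)-5-acetyl-3,6-dihydroxy-2,3-dihydro-1-benzofuran-2-yl]prop-2-en-1-yl acetate | C=C(COC(C)=O)[C@H]1Oc2cc(O)c(C(C)=O)cc2[C@H]1O | intermediate
10 | (2Z)-2-methylbut-2-enoic acid (angelic acid) | C/C=C(/C)C(=O)O | starting material
11 | (2Z)-2-methylbut-2-enoic 2,4,6-trichlorobenzoic anhydride | C/C=C(/C)C(=O)OC(=O)c1c(Cl)cc(Cl)cc1Cl | intermediate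
12 | (2R,3R)-5-acetyl-2-[3-(acetyloxy)prop-1-en-2-yl]-6-hydroxy-2,3-dihydro-1-benzofuran-3-yl (2Z)-2-methylbut-2-enoate | C=C(COC(C)=O)[C@H]1Oc2cc(O)c(C(C)=O)cc2[C@H]1OC(=O)/C(C)=C\C | target

**Step count and risks**

Total step count: 5. Longest linear sequence: 4 (steps 1, 2, 4, 5); step 3 is a one-step branch.

Steps most likely to fail:

1. Step 4. The ortho zinc phenoxide may slow the aryl transfer or erode its facial control. Ethyl transfer, or acetyl migration from the Z-disposed acetoxymethyl arm to the new alkoxide, may compete. Residual ethylzinc may transmetallate to the π-allylpalladium. The ring may close trans if the C3 substituent overrides the ligand.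
   Fallback: the two bond formations are uncoupled and control of C3 is given up. Setting out from 3 and 6, rhodium-catalysed 1,2-addition ([Rh(acac)(CO)2], tri-tert-butylphosphine, aqueous DME) should give the racemic triol 2-[2-(5-acetyl-2,4-dihydroxyphenyl)-2-hydroxyethylidene]propane-1,3-diyl diacetate F1. Tsuji–Trost cyclisation of isolated F1 (Pd2(dba)3·CHCl3, the same bisphosphine used as whichever enantiomer delivers 2R, Et3N, CH2Cl2) should then give, under ligand control at C2, the cis diol 9 and the trans diol 2-[(2R,3S)-5-acetyl-3,6-dihydroxy-2,3-dihydro-1-benzofuran-2-yl]prop-2-en-1-yl acetate F2, to be separated by chromatography. 9 comes back to the route at step 5. F2 is esterified with 10 under Mitsunobu conditions (PPh3, DIAD, toluene, 0 °C) with inversion at C3 and comes back at 12, so both diastereomers end in the target.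

2. Step 2. The electron-rich boronic acid, with oxygen ortho and para to boron, may undergo protodeboronation during the borylation or its work-up.
   Fallback: boron is avoided. Setting out from 1, iodination (ICl, AcOH, rt) should give 1-(2,4-dihydroxy-5-iodophenyl)ethanone F3. Nozaki–Hiyama–Kishi coupling of F3 with 6 (CrCl2, catalytic NiCl2, DMF, rt) should give the racemic triol F1, which is carried on as in the fallback for step 4 through 9 and the trans diol F2, coming back to the route at 9 and at 12.

3. Step 5. Z to E isomerisation of the angeloyl group, loss of the benzylic ester by elimination toward the benzofuran on heating with amine, or competing acylation of the C6 phenol may occur.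
   Fallback: the Z double bond is built after the ester bond. Setting out from 9, esterification with 2-[bis(2,2,2-trifluoroethoxy)phosphoryl]propanoic acid (N,N′-diisopropylcarbodiimide, CH2Cl2, 0 °C) should give the phosphonate ester (2R,3R)-5-acetyl-2-[3-(acetyloxy)prop-1-en-2-yl]-6-hydroxy-2,3-dihydro-1-benzofuran-3-yl 2-[bis(2,2,2-trifluoroethoxy)phosphoryl]propanoate F4. Still–Gennari olefination of F4 with acetaldehyde (KN(SiMe3)2, two equivalents because of the C6 phenol, 18-crown-6, THF, −78 °C) should give the Z ester and comes back at 12.

**Further compounds**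

F1 | step 4 | 2-[2-(5-acetyl-2,4-dihydroxyphenyl)-2-hydroxyethylidene]propane-1,3-diyl diacetate (racemic) | CC(=O)c1cc(C(O)C=C(COC(C)=O)COC(C)=O)c(O)cc1O
F2 | step 4 | 2-[(2R,3S)-5-acetyl-3,6-dihydroxy-2,3-dihydro-1-benzofuran-2-yl]prop-2-en-1-yl acetate | C=C(COC(C)=O)[C@H]1Oc2cc(O)c(C(C)=O)cc2[C@@H]1O
F3 | step 2 | 1-(2,4-dihydroxy-5-iodophenyl)ethanone | CC(=O)c1cc(I)c(O)cc1O
F4 | step 5 | (2R,3R)-5-acetyl-2-[3-(acetyloxy)prop-1-en-2-yl]-6-hydroxy-2,3-dihydro-1-benzofuran-3-yl 2-[bis(2,2,2-trifluoroethoxy)phosphoryl]propanoate | C=C(COC(C)=O)[C@H]1Oc2cc(O)c(C(C)=O)cc2[C@H]1OC(=O)C(C)P(=O)(OCC(F)(F)F)OCC(F)(F)F
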